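Cuts (retro): the O–allyl bonds at O5, O7 and O4'; the pyran ring at O2'–CMe2 and C3'–CH, back to a 2'-O-(1,1-dimethylpropargyl) ether; that ether's O2'–C bond; O1–C2 of ring C; the C3–CH2 prenyl bond; and C2–C3 (1,3-diketone), giving a ring A acetophenone and a ring B benzoate.
Forward: rings A and B are bought. A crossed Claisen condensation joins them, C3 is prenylated, acid closes ring C and unmasks O2' in the same pot, and the 2H-pyran ring is closed last.
Enabling feature: the pyran ring (O2', CMe2, CH=CH, C3', C2') is the valence tautomer of the 1-oxatriene O2'=C2'–C3'=CH–CH=CMe2, an o-quinone methide of ring B. O2' has only one open ortho carbon, C3', because C1' carries ring C.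
The O2'–CMe2 bond is therefore first made as a tether, broken in a [3,3] shift that delivers the C5 unit to the crowded C3', and re-made in the ring closure. Ring B is dearomatised twice on the way, and the allyl cap on O4' shuts out the isomeric 4'-O closure.
Stereochemistry: none to set. The target has no stereocentre, and the pyran alkene is cis by ring size.

Key step: step 8

Remark: the target SMILES contains no stereocentre and no stereogenic open-chain double bond, so the compound is achiral and the constitution alone meets the request for a single enantiomer.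

Step 1
Reactants: 1 2,4,6-trihydroxyacetophenone
Product: 2 1-[2-hydroxy-4,6-bis(allyloxy)phenyl]ethanone
Conditions: allyl bromide (2.1 equiv), K2CO3 (2.2 equiv), acetone, reflux
Reagents that add atoms: allyl bromide, C=CCBr
Why: Williamson etherification takes two phenoxides, while the remaining OH is locked in a hydrogen bond to the acetyl C=O and stays free for the later closure of ring C.

Step 2
Reactants: 3 methyl 2,4-dihydroxybenzoate
Product: 4 methyl 4-(allyloxy)-2-hydroxybenzoate
Conditions: allyl bromide (1.05 equiv), K2CO3 (1.1 equiv), acetone, reflux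
Reagents that add atoms: allyl bromide, C=CCBr
Why: Williamson etherification takes only the more acidic, unchelated 4-OH, because the 2-OH is hydrogen-bonded to the ester carbonyl.

Step 3
Reactants: 4 methyl 4-(allyloxy)-2-hydroxybenzoate
Product: 5 methyl 4-(allyloxy)-2-(methoxymethoxy)benzoate
Conditions: NaH, MOMCl, DMF, 0 °C to rt
Reagents that add atoms: chloromethyl methyl ether, COCCl
Why: O-alkylation of the sodium phenoxide (MOM protection) masks the future O2' with an acid-labile group that is orthogonal to the allyl ethers and falls off in the acid step that closes ring C.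

Step 4
Reactants: 2 1-[2-hydroxy-4,6-bis(allyloxy)phenyl]ethanone; 5 methyl 4-(allyloxy)-2-(methoxymethoxy)benzoate
Product: 6 1-[2-hydroxy-4,6-bis(allyloxy)phenyl]-3-[4-(allyloxy)-2-(methoxymethoxy)phenyl]propane-1,3-dione
Conditions: 2, LiHMDS (3.3 equiv), THF, −78 to 0 °C; then 5, 0 to 50 °C; AcOH quench
Reagents that add atoms: none
Why: In this crossed Claisen condensation the phenoxide–enolate dianion of 2 attacks the non-enolisable ester 5, and deprotonation of the 1,3-diketone formed drives the equilibrium, as in the ester variant of flavone diketone syntheses.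

Step 5
Reactants: 6 1-[2-hydroxy-4,6-bis(allyloxy)phenyl]-3-[4-(allyloxy)-2-(methoxymethoxy)phenyl]propane-1,3-dione
Product: 7 1-[2-hydroxy-4,6-bis(allyloxy)phenyl]-3-[4-(allyloxy)-2-(methoxymethoxy)phenyl]-2-(3-methylbut-2-enyl)propane-1,3-dione (racemic)
Conditions: prenyl bromide (1.1 equiv), K2CO3 (1.5 equiv), acetone, rt to reflux
Reagents that add atoms: prenyl bromide, CC(C)=CCBr
Why: SN2 C-alkylation of the soft 1,3-diketone enolate with an allylic bromide leaves the chelated ring A phenol untouched; the new stereocentre forms racemic, is configurationally labile and is erased in step 6.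

Step 6
Reactants: 7 2-prenylated 1,3-diketone
Product: 9 5,7-bis(allyloxy)-2-[4-(allyloxy)-2-hydroxyphenyl]-3-(3-methylbut-2-enyl)chromen-4-one, via MOM-protected flavone 8 (not isolated)
Conditions: conc. HCl (cat.), MeOH–THF, 55 °C
Reagents that add atoms: none
Why: Acid-catalysed cyclodehydration, as in the closing stage of a Baker–Venkataraman flavone synthesis (the ring A OH adds to the ring B-side carbonyl and water is lost), is followed in the same pot by acetal exchange of the MOM group; the ring A-side carbonyl is di-ortho-substituted and strongly deactivated, so the freed O2'–H should not compete, and allyl ethers and the prenyl group tolerate dilute methanolic acid.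

Step 7
Reactants: 9 5,7-bis(allyloxy)-2-[4-(allyloxy)-2-hydroxyphenyl]-3-(3-methylbut-2-enyl)chromen-4-one
Product: 10 5,7-bis(allyloxy)-2-{4-(allyloxy)-2-[(2-methylbut-3-yn-2-yl)oxy]phenyl}-3-(3-methylbut-2-enyl)chromen-4-one
Conditions: 3-chloro-3-methylbut-1-yne, DBU, CuCl2·2H2O (cat.), MeCN, 0 °C to rt, N2
Reagents that add atoms: 3-chloro-3-methylbut-1-yne, CC(C)(Cl)C#C
Why: Copper-catalysed propargylic etherification, through a copper acetylide that ionises to an allenylidene-type electrophile, is the standard entry to tertiary aryl 1,1-dimethylpropargyl ethers, and O2'–H is the only free phenol here.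

Step 8
Reactants: 10 5,7-bis(allyloxy)-2-{4-(allyloxy)-2-[(2-methylbut-3-yn-2-yl)oxy]phenyl}-3-(3-methylbut-2-enyl)chromen-4-one
Product: 14 5,7,4'-tri-O-allylkuwanon A, via allenyl dienone 11 (not isolated), via allenyl phenol 12 (not isolated), via o-quinone methide 13 (not isolated)
Conditions: o-xylene (degassed), reflux (ca. 140 °C), Ar
Reagents that add atoms: none
Why: Heating starts an aromatic propargyl Claisen [3,3] shift that breaks O2'–CMe2 and joins the alkyne terminus to C3', dearomatising ring B to allenyl dienone 11; enolisation gives allenyl phenol 12, and a [1,5]-H shift from O2'–H to the central allene carbon dearomatises ring B again to the (Z)-o-quinone methide 13. The closest known reaction type is the thermal rearrangement of aryl 1,1-dimethylpropargyl ethers to 2,2-dimethyl-2H-chromenes, which the gem-dimethyl group accelerates. The pyran ring closes by a thermal disrotatory oxa-6π electrocyclisation of the 1-oxatriene in 13 (O2' to CMe2), driven by rearomatisation of ring B. No stereocentre remains, since the sp3 C3' of 11 is erased on enolisation and the new ring alkene is cis by ring size. Site selectivity is needed twice and the substrate secures it: C1' carries ring C, so only C3' can take the shift productively, and O4' is capped as its allyl ether, so only O2'–H can feed the H shift and only O2' can close. Chemoselectivity over the three allyl aryl ethers rests on the much higher temperature their own Claisen shift needs, and the prenyl alkene has no pericyclic partner within reach before the fast ring closure.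

Step 9
Reactants: 14 5,7,4'-tri-O-allylkuwanon A
Product: 15 kuwanon A
Conditions: Pd(PPh3)4 (cat.), morpholine (excess), THF, rt
Reagents that add atoms: none
Why: In this Tsuji–Trost-type deallylation Pd(0) ionises the three unhindered primary allyl aryl ethers to π-allyl complexes that morpholine traps, under neutral conditions that should spare the prenyl alkene and the tertiary, ring-bound C–O bond of the chromene.

Compound list
1 | 2,4,6-trihydroxyacetophenone | CC(=O)c1c(O)cc(O)cc1O | starting material
2 | 1-[2-hydroxy-4,6-bis(allyloxy)phenyl]ethanone | CC(=O)c1c(O)cc(OCC=C)cc1OCC=C | intermediate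
3 | methyl 2,4-dihydroxybenzoate | COC(=O)c1ccc(O)cc1O | starting material
4 | methyl 4-(allyloxy)-2-hydroxybenzoate | COC(=O)c1ccc(OCC=C)cc1O | intermediate
5 | methyl 4-(allyloxy)-2-(methoxymethoxy)benzoate | COC(=O)c1ccc(OCC=C)cc1OCOC | intermediate
6 | 1-[2-hydroxy-4,6-bis(allyloxy)phenyl]-3-[4-(allyloxy)-2-(methoxymethoxy)phenyl]propane-1,3-dione | O=C(CC(=O)c1ccc(OCC=C)cc1OCOC)c1c(O)cc(OCC=C)cc1OCC=C | intermediate
7 | 2-(3-methylbut-2-enyl) derivative of 6, racemic and configurationally labile | O=C(C(CC=C(C)C)C(=O)c1ccc(OCC=C)cc1OCOC)c1c(O)cc(OCC=C)cc1OCC=C | intermediate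
8 | 5,7-bis(allyloxy)-2-[4-(allyloxy)-2-(methoxymethoxy)phenyl]-3-(3-methylbut-2-enyl)chromen-4-one, not isolated | CC(C)=CCc1c(-c2ccc(OCC=C)cc2OCOC)oc2cc(OCC=C)cc(OCC=C)c2c1=O | intermediate
9 | 5,7-bis(allyloxy)-2-[4-(allyloxy)-2-hydroxyphenyl]-3-(3-methylbut-2-enyl)chromen-4-one | CC(C)=CCc1c(-c2ccc(OCC=C)cc2O)oc2cc(OCC=C)cc(OCC=C)c2c1=O | intermediate
10 | 5,7-bis(allyloxy)-2-{4-(allyloxy)-2-[(2-methylbut-3-yn-2-yl)oxy]phenyl}-3-(3-methylbut-2-enyl)chromen-4-one | CC(C)=CCc1c(-c2ccc(OCC=C)cc2OC(C)(C)C#C)oc2cc(OCC=C)cc(OCC=C)c2c1=O | intermediate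
11 | allenyl dienone: ring B as cyclohexa-2,4-dienone with C2'=O and sp3 C3'(H) bearing 3-methylbuta-1,2-dienyl, racemic, not isolated | CC(C)=CCc1c(C2=CC=C(OCC=C)C(C=C=C(C)C)C2=O)oc2cc(OCC=C)cc(OCC=C)c2c1=O | intermediate
12 | allenyl phenol: 2'-hydroxy-3'-(3-methylbuta-1,2-dienyl) analogue of 9, not isolated | CC(C)=CCc1c(-c2ccc(OCC=C)c(C=C=C(C)C)c2O)oc2cc(OCC=C)cc(OCC=C)c2c1=O | intermediate
13 | (Z)-o-quinone methide: ring B with C2'=O and C3'=CH–CH=CMe2, alkenyl chain on the side of C2'=O, not isolated | CC(C)=CCc1c(C2=CC=C(OCC=C)/C(=C/C=C(C)C)C2=O)oc2cc(OCC=C)cc(OCC=C)c2c1=O | intermediate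
14 | 5,7,4'-tri-O-allylkuwanon A: 5,7-bis(allyloxy)-2-[5-(allyloxy)-2,2-dimethyl-2H-chromen-8-yl]-3-(3-methylbut-2-enyl)chromen-4-one | CC(C)=CCc1c(-c2ccc(OCC=C)c3c2OC(C)(C)C=C3)oc2cc(OCC=C)cc(OCC=C)c2c1=O | intermediate
15 | kuwanon A: 5,7-dihydroxy-2-(5-hydroxy-2,2-dimethyl-2H-chromen-8-yl)-3-(3-methylbut-2-enyl)chromen-4-one | CC(C)=CCc1c(-c2ccc(O)c3c2OC(C)(C)C=C3)oc2cc(O)cc(O)c2c1=O | target

Total step count: 9. Longest linear sequence: 8 (steps 2 to 9, from compound 3).

Steps most likely to fail

Step 7. Ether formation at the crowded O2', which sits next to the twisted, 3-prenylated chromone, may stall, and the tertiary chloride may be consumed by elimination before the phenoxide captures it. The fallback sets out from 9 and avoids the ether altogether. Compound 9 is heated with 3-methylbut-2-enal and phenylboronic acid (AcOH cat., toluene, Dean–Stark reflux). Boron binds O2' and the aldehyde oxygen and delivers the aldehyde carbon to the only open ortho carbon, C3'. This gives the temporary six-membered cyclic boronate 2-phenyl-4-(2-methylprop-1-enyl)-4H-1,3,2-benzodioxaborin F1 (racemic). On continued heating F1 fragments to the same o-quinone methide 13, which closes by oxa-6π electrocyclisation. The fallback comes back to the route at 14.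

Step 8. The [3,3] shift into C3', which lies between two oxygen substituents, may need a temperature at which the allyl ethers start to migrate. The allenyl phenol may also be diverted by oligomerisation before the H shift. The fallback sets out from 10 and reaches the o-quinone methide by oxidation instead. Semi-hydrogenation (H2, Lindlar catalyst, quinoline, EtOAc) should give the 2'-O-(1,1-dimethylallyl) ether F2. Its aromatic Claisen rearrangement runs at lower temperature (toluene, ca. 110 °C) and should give the 2'-hydroxy-3'-prenyl flavone F3. DDQ (benzene, rt to 80 °C) then abstracts hydride from the benzylic CH2 on the electron-rich ring B, while the CH2 on the electron-poor C3 stays untouched. This gives 13, which closes. The fallback comes back to the route at 14.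

Step 4. The intermolecular acylation may be slow, because ester 5 is electron-rich and ortho-substituted, so proton exchange and slow decay of the dianion could outrun C–C bond formation. The fallback sets out from 5 and makes the acyl transfer intramolecular. Saponification (LiOH, THF–H2O, then citric acid) should give 4-(allyloxy)-2-(methoxymethoxy)benzoic acid F4. Esterification with phenol 2 (EDCI, DMAP, CH2Cl2) should give the aryl ester 2-acetyl-3,5-bis(allyloxy)phenyl 4-(allyloxy)-2-(methoxymethoxy)benzoate F5. A Baker–Venkataraman rearrangement (KOH, pyridine, 50 °C) then moves the aroyl group from oxygen to the acetyl carbon. The fallback comes back to the route at 6.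

Further compounds
F1 | step 7 | 2-phenyl-4-(2-methylprop-1-enyl)-4H-1,3,2-benzodioxaborin fused at O2'/C3' of 9 (racemic) | CC(C)=CCc1c(-c2ccc(OCC=C)c3c2OB(c2ccccc2)OC3C=C(C)C)oc2cc(OCC=C)cc(OCC=C)c2c1=O
F2 | step 8 | 5,7-bis(allyloxy)-2-{4-(allyloxy)-2-[(2-methylbut-3-en-2-yl)oxy]phenyl}-3-(3-methylbut-2-enyl)chromen-4-one | CC(C)=CCc1c(-c2ccc(OCC=C)cc2OC(C)(C)C=C)oc2cc(OCC=C)cc(OCC=C)c2c1=O
F3 | step 8 | 5,7-bis(allyloxy)-2-[4-(allyloxy)-2-hydroxy-3-(3-methylbut-2-enyl)phenyl]-3-(3-methylbut-2-enyl)chromen-4-one | CC(C)=CCc1c(-c2ccc(OCC=C)c(CC=C(C)C)c2O)oc2cc(OCC=C)cc(OCC=C)c2c1=O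
F4 | step 4 | 4-(allyloxy)-2-(methoxymethoxy)benzoic acid | OC(=O)c1ccc(OCC=C)cc1OCOC
F5 | step 4 | 2-acetyl-3,5-bis(allyloxy)phenyl 4-(allyloxy)-2-(methoxymethoxy)benzoate | CC(=O)c1c(OC(=O)c2ccc(OCC=C)cc2OCOC)cc(OCC=C)cc1OCC=C
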